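I decided to leave the three flasks closed under the held gas for the full run, and to reckon beforehand what the next person at the bench should find.

common to all: substrate 1.0 M; gas phase 77 mM (held); time 3.0 min
- oak: free catalyst 0.5 mol%
- birch: free catalyst 0.75 mol%
- maple: free catalyst 1.1 mol%

    gas phase ⇌ dissolved gas, rate k1*(csat - [dissolved gas]) (k1 = 1.37 s⁻¹, csat = 77 mM)
    substrate + dissolved gas + free catalyst → free catalyst + target (k2 = 263 M⁻² s⁻¹)
    free catalyst + target → spent catalyst (k3 = 0.0528 M⁻¹ s⁻¹)
    target + free catalyst ⇌ isomer of the product + free catalyst, rate k4*[free catalyst]*[target] forward; the back reaction follows from the equilibrium constant (K4 = 0.321, k4 = 8.86 M⁻¹ s⁻¹)

- at the start none of the gas is dissolved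
- run time (oak): 3.0 min

1. which of the two there is more of at the end, oak (target / isomer of the product)
2. which of the two there is more of at the end, birch (target / isomer of the product)
3. which of the two there is more of at the end, maple (target / isomer of the product)
4. amount of target at the end, in percent of the substrate charged, oak
5. amount of target at the end, in percent of the substrate charged, birch
6. amount of target at the end, in percent of the substrate charged, maple

Each flask started with substrate and free catalyst, and with gas beginning to cross into solution. Steps 2 and 4 both run on free catalyst, so I compared them per unit of it. With dissolved gas taken at 77 mM, the pair of target and isomer relaxes 1.80 times as fast as substrate is consumed, and the loading cancels from that ratio. That margin is small, so I took step 4 as being at equilibrium only as an approximation for the end of the run. That gave 75.7% as the equilibrium share, the fraction of the product that remains target once step 4 has equilibrated.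

My note said to expect target ahead of isomer by 3.12 to one in each flask, with target equal to this share of the substrate converted. I did not reckon the conversion itself, but I expected target to rise with loading from oak to maple. The note also said not to extend the run. With target near that share of the substrate charged, free catalyst halves by step 3 every 17.3 s, which is shorter than the 3.0 min of the run.

The forecast named target, target and target as the larger in oak, birch and maple, with 73.5%, 74.6% and 74.7% of target, on the ground that “isomerisation is fast enough to nearly reach that ratio”.

The simulation gave target, target and target as the larger in oak, birch and maple, with 72.9%, 74.3% and 74.7% of target against 21.8%, 23.3% and 23.9% of isomer.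

At 3.00 min, with free catalyst at 0.172% of its charge, the relaxation half-life of the pair in oak was 36.9 min, longer than the run. Oak ended with target at 77.0% of target and isomer together, against the equilibrium share of 75.7%. In a neighbour flask, oak with 0.12 mol% of free catalyst, target ended at 83.6% of target and isomer together, with 31% of the substrate left.

(The numbers stand for no real mixture; the flask was simulated.)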